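## Structural features

The target is a cembranolide: a 14-membered carbocycle (ring A, C1–C14) trans-fused across C1–C2 to an α-methylene-γ-butyrolactone (ring B: C1, C2, O, C16, C15, with exocyclic C15=C17). A trisubstituted epoxide (C3–C4, methyl on C4) lies next to the lactone carbinol C2, and the acetoxy carbon C14 lies on the other side of C1. C14, C1, C2, C3 and C4 therefore form an unbroken row of five stereocentres (14S, 1R, 2S, 3R, 4R). The rest of ring A carries no stereocentres but two E-trisubstituted olefins, C7=C8 and C11=C12, separated by C9H2–C10H2. The fragile groups are the α-methylene lactone (Michael acceptor), the acid-sensitive epoxide, and the C14 oxygen, which is γ to the lactone carbonyl and can take over the acyl group once it is free. The five stereocentres can be set on an open chain with reagent control; the real difficulty is closing ring A, which has no conformational bias, while fixing a trisubstituted olefin geometry and the last stereocentre. The key step uses the array C14(O)–C13H2–C12(CH3)=C11H–C10H2, a homoallylic carbinol with an E-trisubstituted olefin, which is the product pattern of a reductive 1,4-hydroalkylation of a 2-methyl-1,3-diene (C10–C13) by a C14 aldehyde.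

## Logic of the disconnections

24 to 23 to 22: the C14 O–acetyl bond and then the O–Si bond are cut. An acetate would not survive the enolate chemistry that makes C15=C17, and the free C14 hydroxyl should exist for one step only because it can capture the lactone acyl group. No skeleton is removed, but 22 becomes the last compound that must tolerate base. The forward steps need a desilylation that spares epoxide and enoate.

22 to 18 (through 20 and 21): C15=C17 is cut. A conjugated lactone would compete with the aldehyde for zerovalent nickel and for hydride, so the ring is closed on the saturated lactone. The forward step needs enolisation at C15 only; this is secured because C15 is the only carbon α to a carbonyl and C1 bears no leaving group.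

18 to 17: the C13–C14 bond is cut. This opens ring A, removes the C14 stereocentre and the C11=C12 geometry problem, and returns C10–C13 to a terminal diene. The result is an open chain whose four remaining stereocentres sit in one compact C1–C4 unit. The forward step must bond at C13, deliver hydrogen to C10, give the E olefin and 14S, and close the ring in preference to oligomerising.

17 to 16 to 15: only the oxidation level of C14 changes. The epimerisable, β-acyloxy aldehyde is made immediately before use, and its carbon arrives as the acyl carbon of the auxiliary. The forward reduction must take the imide and leave the lactone.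

15 to 12 plus 9: the C1–C2 bond and the lactone O–C16 bond are cut. One auxiliary-controlled syn aldol sets C1 and C2 together, and a syn adduct maps onto the trans lactone. A cut at C2–C3 (alkenyl-metal addition to an α-branched aldehyde whose two α-arms are both CH2X groups) would offer little facial bias at C2 and was rejected. A methyl ester is used so that lactonisation needs no strong acid next to the epoxide. The forward step demands that the enolate face selection overrides the Felkin preference of 9.

9 to 8 to 7: the two C–O bonds of the epoxide are cut. Reagent-controlled epoxidation of a primary allylic alcohol sets C3 and C4 and touches only one of four olefins. The forward step needs the correct tartrate enantiomer and acid-free handling.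

7 to 6 to 3 plus 4: the C9–C10 bond is cut between an allylic carbon and the diene. This is convergent, and both olefin geometries come from defined precursors. The forward coupling must occur at the primary allyl terminus with retention, and the bromide must react ahead of the acetate.

3 to 2 to 1: the C9–Br and C9–O bonds are cut. 1 already holds C2–C9 with both methyls and the C3=C4 geometry; allylic oxidation of its E-methyl supplies C9.

12 to 10 plus 11: the N–acyl bond is cut; both pieces are commercial.

## Other disconnections considered

Alternative 1: the cut is C5–C6, reached through a ring-expanded ester. The forward key step would be a Carroll-type decarboxylative allylation: Pd(PPh3)4 (zerovalent palladium) ionises the C6 allylic ester of the 16-membered β-keto lactone A1, CO2 is lost, and the C5 enolate recombines at C6 to give the 14-membered C4 ketone A2.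
- In its favour: A1 would come from a macrolactonisation, a dependable ring closure. The contraction is an intramolecular ion-pair recombination that touches no stereocentre. C14 and the lactone are in place before the ring closes, and no epimerisable aldehyde is involved. On these points it is the equal or the better of the chosen plan.
- Against it here: recombination could occur at C8 as well as C6, and the allylpalladium intermediate can erode the C7=C8 geometry. A2 still lacks the C4 methyl and the epoxide, so a facially controlled methyl addition to a ketone in a flexible ring, ether cleavage, activation of the C3 oxygen and closure with inversion at C3 must follow, then the silyl-to-acetyl exchange and methylenation.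
- Comparison: the chosen plan closes the ring on a compound that already holds all oxygen functions and all but one stereocentre, and needs four steps afterwards. Alternative 1 is mechanistically safer at the ring closure but leaves more of the structure unmade, with two extra protecting groups and a clearly longer endgame.

Alternative 2: the cut is C11–C12, at the alkyne oxidation level. The molybdenum alkylidyne Mo(≡CC6H4OMe)(OSiPh3)3 would metathesise the two methyl-capped alkynes of diyne A3 to the 14-membered cycloalkyne A4. A hydroxyl-directed trans-hydrostannation and a methyl cross-coupling would then make the E-olefin.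
- In its favour: ring-closing alkyne metathesis is well established for rings of this size and is indifferent to epoxide and lactone. The E geometry would follow from the trans-addition mechanism. C14 is set before ring closure. In precedent for the macrocyclisation, and in independence of C14 from the ring closure, it is better than the chosen plan; in control of olefin geometry it is at least equal.
- Against it here: the ring closure creates neither the methyl-bearing olefin nor a stereocentre, so two more metal-mediated steps with stoichiometric tin follow. Regiocontrol of the hydrostannation would rest on a homopropargylic hydroxyl, one carbon further away than the best-behaved case. The tin hydride and the free hydroxyl meet an α-methylene lactone. A3 needs two methyl-capped alkynes and a separately controlled C14 carbinol.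
- Comparison: the chosen plan makes ring, olefin and C14 in one operation from a shorter precursor. Alternative 2 trades that economy for a ring closure of known reliability.

Alternative 3: the cut is C12–C13. Ni(cod)2 with PBu3 and Et3B would couple the methyl-capped alkyne of A5 with its terminal C13–C14 epoxide, opening at C13 and adding hydrogen syn to C11, to give the macrocyclic C14 alcohol A6.
- In its favour: C14 would be carried in by the epoxide and transferred stereospecifically. This is better than the chosen plan, where C14 depends on facial selectivity. A5 has no epimerisable aldehyde, so its stability is equal or better. Syn addition gives the E olefin. A6 is one silylation away from 18.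
- Against it here: the two alkyne carbons differ only as methyl against methylene, so the choice of which carbon bonds (endocyclic olefin against exocyclic ethylidene) is weakly controlled. The substrate holds a second epoxide next to a Lewis-acidic borane. The terminal epoxide next to C1 needs its own stereoselective synthesis. As a macrocyclisation the reaction is as unprecedented as the chosen one.
- Comparison: both are new ring closures of the same risk class. The chosen plan has the regiochemically unambiguous partner (one unsubstituted diene terminus) and a precursor reached directly from an aldehyde; Alternative 3 has the more secure C14.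

Key step: step 11

Remark on the chemistry: locants are cembrane locants; the C1 label changes between S (15, 17–22) and R (16, 23, 24) through substituent priorities only, with no inversion; C15 of 20 and 21 is an inconsequential epimer mixture; the cyclopentadienyl rings of 5 are drawn σ-bonded in its SMILES.

## Steps

Step 1
Reactants: 1 geranyl acetate
Product: 2 (2E,6E)-8-hydroxy-3,7-dimethylocta-2,6-dien-1-yl acetate
Conditions: SeO2 (cat.), t-BuOOH, salicylic acid (cat.), CH2Cl2, rt
Reagents that add atoms: tert-butyl hydroperoxide, CC(C)(C)OO (net oxygen source, delivered through catalytic SeO2)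
Why: Selenium dioxide allylic oxidation (ene reaction, then [2,3]-sigmatropic shift) should attack the E-methyl of the electron-richer terminal olefin; the C2=C3 olefin is deactivated by the allylic acetate.

Step 2
Reactants: 2 (2E,6E)-8-hydroxy-3,7-dimethylocta-2,6-dien-1-yl acetate
Product: 3 (2E,6E)-8-bromo-3,7-dimethylocta-2,6-dien-1-yl acetate
Conditions: CBr4, PPh3, CH2Cl2, 0 °C
Reagents that add atoms: carbon tetrabromide, BrC(Br)(Br)Br
Why: Appel bromination; SN2 displacement at the primary allylic carbon should proceed without allylic transposition and leave the acetate untouched.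

Step 3
Reactants: 3 (2E,6E)-8-bromo-3,7-dimethylocta-2,6-dien-1-yl acetate; 4 2-methylbut-1-en-3-yne
Product: 6 (2E,6E,9E)-3,7,11-trimethyldodeca-2,6,9,11-tetraen-1-yl acetate, via dienylzirconocene chloride 5 (not isolated)
Conditions: 4, Cp2Zr(H)Cl, THF, rt; then 3, Pd(PPh3)4 (5 mol%), THF, rt
Reagents that add atoms: none
Why: Syn hydrozirconation of the terminal alkyne fixes the E geometry of the future C10=C11; Negishi-type palladium-catalysed allyl–alkenyl coupling should then join C9–C10 at the unhindered allyl terminus with retention of the trisubstituted olefin. The allylic bromide ionises far faster than the allylic acetate.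

Step 4
Reactants: 6 (2E,6E,9E)-3,7,11-trimethyldodeca-2,6,9,11-tetraen-1-yl acetate
Product: 7 (2E,6E,9E)-3,7,11-trimethyldodeca-2,6,9,11-tetraen-1-ol
Conditions: K2CO3, MeOH, rt
Reagents that add atoms: none
Why: Base-catalysed transesterification; the conditions are too mild to move the skipped olefins into conjugation.

Step 5
Reactants: 7 (2E,6E,9E)-3,7,11-trimethyldodeca-2,6,9,11-tetraen-1-ol
Product: 8 [(2R,3R)-3-[(3E,6E)-4,8-dimethylnona-3,6,8-trien-1-yl]-3-methyloxiran-2-yl]methanol
Conditions: Ti(OiPr)4 (cat.), D-(−)-diethyl tartrate, t-BuOOH, 4 Å molecular sieves, CH2Cl2, −20 °C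
Reagents that add atoms: tert-butyl hydroperoxide, CC(C)(C)OO
Why: Katsuki–Sharpless asymmetric epoxidation; titanium binds only the allylic alcohol, so only the olefin that becomes C3–C4 reacts. The D-(−)-tartrate ligand should deliver oxygen to the face that gives the (2R,3R)-epoxy alcohol, i.e. 3R,4R of the target.

Step 6
Reactants: 8 [(2R,3R)-3-[(3E,6E)-4,8-dimethylnona-3,6,8-trien-1-yl]-3-methyloxiran-2-yl]methanol
Product: 9 (2S,3R)-3-[(3E,6E)-4,8-dimethylnona-3,6,8-trien-1-yl]-3-methyloxirane-2-carbaldehyde
Conditions: Dess–Martin periodinane, pyridine, CH2Cl2, 0 °C to rt; used crude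
Reagents that add atoms: none
Why: Dess–Martin oxidation under buffered conditions; the α-carbon is an epoxide carbon and cannot epimerise, and the olefins are inert to the reagent.

Step 7
Reactants: 10 (S)-4-benzyl-1,3-oxazolidin-2-one; 11 methyl 4-chloro-4-oxobutanoate
Product: 12 methyl 4-[(4S)-4-benzyl-2-oxo-1,3-oxazolidin-3-yl]-4-oxobutanoate
Conditions: Et3N, DMAP (cat.), CH2Cl2, 0 °C to rt
Reagents that add atoms: none
Why: DMAP-catalysed N-acylation of the oxazolidinone by the acid chloride; the methyl ester is not touched.

Step 8
Reactants: 12 methyl 4-[(4S)-4-benzyl-2-oxo-1,3-oxazolidin-3-yl]-4-oxobutanoate; 9 (2S,3R)-3-[(3E,6E)-4,8-dimethylnona-3,6,8-trien-1-yl]-3-methyloxirane-2-carbaldehyde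
Product: 15 (4S)-4-benzyl-3-{[(2S,3S)-2-[(2R,3R)-3-[(3E,6E)-4,8-dimethylnona-3,6,8-trien-1-yl]-3-methyloxiran-2-yl]-5-oxooxolan-3-yl]carbonyl}-1,3-oxazolidin-2-one, via dibutylboron Z-enolate 13 (not isolated), via syn-aldol hydroxy ester 14 (not isolated)
Conditions: 12, Bu2BOTf, iPr2NEt, CH2Cl2, −78 to 0 °C; 9, −78 to 0 °C; pH 7 buffer, MeOH, H2O2, 0 °C; then pyridinium p-toluenesulfonate (cat.), CH2Cl2, rt
Reagents that add atoms: none
Why: Evans syn-aldol reaction through a Zimmerman–Traxler chair of the Z-boron enolate; the (S)-benzyl auxiliary should fix C1 and C2 together and override the opposite Felkin preference of the epoxy aldehyde. The γ-hydroxy methyl ester then lactonises with loss of methanol, and a syn adduct gives the trans-disubstituted lactone.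

Step 9
Reactants: 15 (4S)-4-benzyl-3-{[(2S,3S)-2-[(2R,3R)-3-[(3E,6E)-4,8-dimethylnona-3,6,8-trien-1-yl]-3-methyloxiran-2-yl]-5-oxooxolan-3-yl]carbonyl}-1,3-oxazolidin-2-one
Product: 16 (4R,5S)-5-[(2R,3R)-3-[(3E,6E)-4,8-dimethylnona-3,6,8-trien-1-yl]-3-methyloxiran-2-yl]-4-(hydroxymethyl)oxolan-2-one
Conditions: NaBH4, THF/H2O (4:1), 0 °C; NH4Cl quench
Reagents that add atoms: none
Why: Reductive cleavage of the N-acyl oxazolidinone by borohydride; the imide carbonyl is more electrophilic than the lactone, so C14 should be reduced selectively and the auxiliary released.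

Step 10
Reactants: 16 (4R,5S)-5-[(2R,3R)-3-[(3E,6E)-4,8-dimethylnona-3,6,8-trien-1-yl]-3-methyloxiran-2-yl]-4-(hydroxymethyl)oxolan-2-one
Product: 17 (2S,3S)-2-[(2R,3R)-3-[(3E,6E)-4,8-dimethylnona-3,6,8-trien-1-yl]-3-methyloxiran-2-yl]-5-oxooxolane-3-carbaldehyde
Conditions: Dess–Martin periodinane, pyridine, CH2Cl2, 0 °C; used at once
Reagents that add atoms: none
Why: Dess–Martin oxidation under buffered, non-basic conditions; these avoid epimerisation at C1 and β-elimination of the lactone carboxylate in the β-acyloxy aldehyde.

Step 11
Reactants: 17 (2S,3S)-2-[(2R,3R)-3-[(3E,6E)-4,8-dimethylnona-3,6,8-trien-1-yl]-3-methyloxiran-2-yl]-5-oxooxolane-3-carbaldehyde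
Product: 18 (1S,2S,3R,4R,7E,11E,14S)-3,4-epoxy-14-(triethylsilyloxy)-17-norcembra-7,11-dien-16,2-olide
Conditions: Ni(cod)2 (20 mol%), PPh3 (40 mol%), Et3SiH (5 equiv), degassed THF, rt; 17 added slowly to 0.002 M
Reagents that add atoms: triethylsilane, CC[SiH](CC)CC
Why: Proposed new method: zerovalent nickel binds the diene and the aldehyde and undergoes oxidative cyclisation, joining C13 to C14 and giving an oxanickelacycle of divalent nickel in which C10–C12 are held as an η3-allyl ligand; Et3SiH then silylates the alkoxide and passes hydride to nickel, and reductive elimination places that hydrogen on C10 and returns zerovalent nickel. The closest known reaction type is the nickel-catalysed three-component reductive coupling of 1,3-dienes, aldehydes and trialkylsilanes to E-homoallylic silyl ethers, established between separate partners and for five- to seven-membered rings but not for a macrocycle. Ring A closes end to end (C13 of the diene onto C14), an endo-type closure that leaves the new C11=C12 olefin inside the ring and is favoured by slow addition at high dilution. C13 is the only unsubstituted diene terminus, so sterics and the larger orbital coefficient should direct bond formation there and hydrogen to C10 (1,4-mode). The E geometry of C11=C12 should follow from the syn arrangement of the η3-allyl ligand, which equilibrates faster than hydride transfer. C14 is controlled by the adjacent C1 stereocentre of the trans-lactone: Felkin–Anh attack anti to the C1–C2 bond, which carries the bulky epoxide arm, gives 14S. The needed chemoselectivity rests on the inertness of the saturated lactone, the trisubstituted epoxide and the isolated C7=C8 olefin toward zerovalent nickel, and the neutral medium spares the epimerisable β-acyloxy aldehyde.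

Step 12
Reactants: 18 (1S,2S,3R,4R,7E,11E,14S)-3,4-epoxy-14-(triethylsilyloxy)-17-norcembra-7,11-dien-16,2-olide
Product: 20 15-[(dimethylamino)methyl] derivative of 18 (C15 epimers), via lithium lactone enolate 19 (not isolated)
Conditions: LiN(SiMe3)2, THF, −78 °C; then CH2=NMe2+ I−, −78 °C to rt
Reagents that add atoms: dimethylmethyleneiminium iodide, C=[N+](C)C.[I-]
Why: Mannich reaction of the lithium enolate with Eschenmoser's salt; C15 is the only carbon α to a carbonyl and C1 carries no leaving group, so no elimination should compete. The new C15 centre is destroyed in the next step.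

Step 13
Reactants: 20 15-[(dimethylamino)methyl] derivative of 18 (C15 epimers)
Product: 22 (1S,2S,3R,4R,7E,11E,14S)-3,4-epoxy-14-(triethylsilyloxy)cembra-7,11,15(17)-trien-16,2-olide, via trimethylammonium iodide 21 (not isolated)
Conditions: MeI, MeOH, rt; then NaHCO3 (aq), CH2Cl2, rt
Reagents that add atoms: none
Why: N-methylation followed by E1cB (Hofmann-type) elimination of trimethylamine should give the exocyclic methylene under conditions too mild to harm epoxide or silyl ether.

Step 14
Reactants: 22 (1S,2S,3R,4R,7E,11E,14S)-3,4-epoxy-14-(triethylsilyloxy)cembra-7,11,15(17)-trien-16,2-olide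
Product: 23 (1R,2S,3R,4R,7E,11E,14S)-3,4-epoxy-14-hydroxycembra-7,11,15(17)-trien-16,2-olide
Conditions: HF·pyridine, pyridine, THF, 0 °C; used directly
Reagents that add atoms: none
Why: Fluoride-mediated cleavage of the secondary triethylsilyl ether; the pyridine buffer should protect the epoxide, and the absence of a free alkoxide should suppress lactone migration to O14 and conjugate addition.

Step 15
Reactants: 23 (1R,2S,3R,4R,7E,11E,14S)-3,4-epoxy-14-hydroxycembra-7,11,15(17)-trien-16,2-olide
Product: 24 (1R,2S,3R,4R,7E,11E,14S)-14-acetoxy-3,4-epoxycembra-7,11,15(17)-trien-16,2-olide (CNP0294029.1)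
Conditions: Ac2O, pyridine, DMAP (cat.), CH2Cl2, 0 °C
Reagents that add atoms: acetic anhydride, CC(=O)OC(C)=O
Why: DMAP-catalysed acetylation of the secondary alcohol; no stereocentre is touched and acylation should outrun acyl migration.

## Compound list

1 | geranyl acetate | CC(C)=CCC/C(C)=C/COC(C)=O | starting material
2 | (2E,6E)-8-hydroxy-3,7-dimethylocta-2,6-dien-1-yl acetate | CC(=O)OC/C=C(C)/CC/C=C(C)/CO | intermediate
3 | (2E,6E)-8-bromo-3,7-dimethylocta-2,6-dien-1-yl acetate | CC(=O)OC/C=C(C)/CC/C=C(C)/CBr | intermediate
4 | 2-methylbut-1-en-3-yne | C=C(C)C#C | starting material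
5 | chlorobis(cyclopentadienyl)[(1E)-3-methylbuta-1,3-dien-1-yl]zirconium | C=C(C)/C=C/[Zr](Cl)(C1C=CC=C1)C1C=CC=C1 | intermediate (not isolated)
6 | (2E,6E,9E)-3,7,11-trimethyldodeca-2,6,9,11-tetraen-1-yl acetate | CC(=O)OC/C=C(C)/CC/C=C(C)/C/C=C/C(C)=C | intermediate
7 | (2E,6E,9E)-3,7,11-trimethyldodeca-2,6,9,11-tetraen-1-ol | OC/C=C(C)/CC/C=C(C)/C/C=C/C(C)=C | intermediate
8 | [(2R,3R)-3-[(3E,6E)-4,8-dimethylnona-3,6,8-trien-1-yl]-3-methyloxiran-2-yl]methanol | OC[C@H]1O[C@]1(C)CC/C=C(C)/C/C=C/C(C)=C | intermediate
9 | (2S,3R)-3-[(3E,6E)-4,8-dimethylnona-3,6,8-trien-1-yl]-3-methyloxirane-2-carbaldehyde | O=C[C@H]1O[C@]1(C)CC/C=C(C)/C/C=C/C(C)=C | intermediate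
10 | (S)-4-benzyl-1,3-oxazolidin-2-one | O=C1N[C@@H](Cc2ccccc2)CO1 | starting material
11 | methyl 4-chloro-4-oxobutanoate | COC(=O)CCC(Cl)=O | starting material
12 | methyl 4-[(4S)-4-benzyl-2-oxo-1,3-oxazolidin-3-yl]-4-oxobutanoate | COC(=O)CCC(=O)N1[C@@H](Cc2ccccc2)COC1=O | intermediate
13 | dibutylboron (Z)-enolate of 12 | COC(=O)C/C=C(\OB(CCCC)CCCC)N1[C@@H](Cc2ccccc2)COC1=O | intermediate (not isolated)
14 | methyl (3S,4S)-3-{[(4S)-4-benzyl-2-oxo-1,3-oxazolidin-3-yl]carbonyl}-4-[(2R,3R)-3-[(3E,6E)-4,8-dimethylnona-3,6,8-trien-1-yl]-3-methyloxiran-2-yl]-4-hydroxybutanoate | O=C(N1[C@@H](Cc2ccccc2)COC1=O)[C@@H](CC(=O)OC)[C@H](O)[C@H]1O[C@]1(C)CC/C=C(C)/C/C=C/C(C)=C | intermediate (not isolated)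
15 | (4S)-4-benzyl-3-{[(2S,3S)-2-[(2R,3R)-3-[(3E,6E)-4,8-dimethylnona-3,6,8-trien-1-yl]-3-methyloxiran-2-yl]-5-oxooxolan-3-yl]carbonyl}-1,3-oxazolidin-2-one | O=C(N1[C@@H](Cc2ccccc2)COC1=O)[C@H]1CC(=O)O[C@@H]1[C@H]1O[C@]1(C)CC/C=C(C)/C/C=C/C(C)=C | intermediate
16 | (4R,5S)-5-[(2R,3R)-3-[(3E,6E)-4,8-dimethylnona-3,6,8-trien-1-yl]-3-methyloxiran-2-yl]-4-(hydroxymethyl)oxolan-2-one | OC[C@H]1CC(=O)O[C@@H]1[C@H]1O[C@]1(C)CC/C=C(C)/C/C=C/C(C)=C | intermediate
17 | (2S,3S)-2-[(2R,3R)-3-[(3E,6E)-4,8-dimethylnona-3,6,8-trien-1-yl]-3-methyloxiran-2-yl]-5-oxooxolane-3-carbaldehyde (precursor of the key step) | O=C[C@H]1CC(=O)O[C@@H]1[C@H]1O[C@]1(C)CC/C=C(C)/C/C=C/C(C)=C | intermediate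
18 | (1S,2S,3R,4R,7E,11E,14S)-3,4-epoxy-14-(triethylsilyloxy)-17-norcembra-7,11-dien-16,2-olide (product of the key step) | C1C(=O)O[C@H]2[C@H]1[C@@H](O[Si](CC)(CC)CC)C/C(C)=C/CC/C(C)=C/CC[C@@]1(C)O[C@H]21 | intermediate
19 | lithium enolate of 18 (C15=C16–OLi) | C1=C(O[Li])O[C@H]2[C@H]1[C@@H](O[Si](CC)(CC)CC)C/C(C)=C/CC/C(C)=C/CC[C@@]1(C)O[C@H]21 | intermediate (not isolated)
20 | 15-[(dimethylamino)methyl] derivative of 18 (C15 epimers) | CN(C)CC1C(=O)O[C@H]2[C@H]1[C@@H](O[Si](CC)(CC)CC)C/C(C)=C/CC/C(C)=C/CC[C@@]1(C)O[C@H]21 | intermediate
21 | N-methyl quaternary ammonium iodide of 20 | C[N+](C)(C)CC1C(=O)O[C@H]2[C@H]1[C@@H](O[Si](CC)(CC)CC)C/C(C)=C/CC/C(C)=C/CC[C@@]1(C)O[C@H]21.[I-] | intermediate (not isolated)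
22 | (1S,2S,3R,4R,7E,11E,14S)-3,4-epoxy-14-(triethylsilyloxy)cembra-7,11,15(17)-trien-16,2-olide | C=C1C(=O)O[C@H]2[C@H]1[C@@H](O[Si](CC)(CC)CC)C/C(C)=C/CC/C(C)=C/CC[C@@]1(C)O[C@H]21 | intermediate
23 | (1R,2S,3R,4R,7E,11E,14S)-3,4-epoxy-14-hydroxycembra-7,11,15(17)-trien-16,2-olide | C=C1C(=O)O[C@H]2[C@H]1[C@@H](O)C/C(C)=C/CC/C(C)=C/CC[C@@]1(C)O[C@H]21 | intermediate
24 | (1R,2S,3R,4R,7E,11E,14S)-14-acetoxy-3,4-epoxycembra-7,11,15(17)-trien-16,2-olide (CNP0294029.1) | C=C1C(=O)O[C@H]2[C@H]1[C@@H](OC(C)=O)C/C(C)=C/CC/C(C)=C/CC[C@@]1(C)O[C@H]21 | target

## Step count and least certain steps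

Total: 15 steps. Longest linear sequence: 14 steps (steps 1–6 and 8–15, from 1); step 7 is a one-step side branch.

Step 11 (key step, proposed new method).
- What may go wrong: intermolecular coupling and diene oligomerisation may outrun ring closure. Bond formation may occur at C10, or hydrogen may go to C12 (1,2-mode), in place of the 1,4-mode. E control at C11=C12 may be eroded because the allyl terminus C12 carries two carbon substituents. Facial selectivity at C14 may be weak. The aldehyde may simply be hydrosilylated.
- Fallback (known chemistry, ring-closing metathesis at C11=C12), setting out from 3 and returning at 18: Stille coupling of 3 with allyltributylstannane (Pd2(dba)3, AsPh3) would give (2E,6E)-3,7-dimethylundeca-2,6,10-trien-1-yl acetate F1. The operations of steps 4 to 6 would lead through the trienol F2 and the (2R,3R)-epoxy alcohol F3 to the epoxy aldehyde F4. The aldol reaction and lactonisation of step 8 with 13 would give the trans-lactone imide F5, and the operations of steps 9 and 10 the hydroxymethyl lactone F6 and the lactone aldehyde F7. Allylboration of F7 with 2-methylallylboronic acid pinacol ester (no Lewis acid, Felkin–Anh control as in step 11) would give the C14 methallyl carbinol F8. Silylation (Et3SiCl, imidazole) would give its triethylsilyl ether F9. Ring-closing metathesis of the C11 vinyl group with the C12 isopropenyl group (second-generation Grubbs catalyst, high dilution) would close ring A to 18 with loss of ethene. The C11=C12 geometry would then be under thermodynamic rather than mechanistic control.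

Step 8.
- What may go wrong: the pairing is mismatched, so facial selectivity at C2 may be lower than usual for this auxiliary. The boron Lewis acid may open or rearrange the epoxy aldehyde. Lactonisation may be incomplete, or acid-induced epoxide opening may accompany it.
- Fallback, setting out from 7 and returning at 14: MnO2 oxidation of 7 would give (2E,6E,9E)-3,7,11-trimethyldodeca-2,6,9,11-tetraenal F10. The same enolate 13 would add to this achiral enal under pure auxiliary control to give the syn-aldol allylic alcohol F11. Hydroxyl-directed epoxidation (VO(acac)2, t-BuOOH) would then give 14; A(1,3) strain between the C4 methyl and C1 places oxygen syn to the hydroxyl, which is the relationship the target requires. 14 lactonises to 15 as in step 8.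

Step 9.
- What may go wrong: the lactone may be over-reduced, or the lactone acyl group may migrate to the new primary alkoxide under the basic conditions.
- Fallback, setting out from 15 and returning at 16: LiOH/H2O2 at 0 °C would cleave the imide to the lactone carboxylic acid F12 (re-lactonised on buffering to pH 4). Isobutyl chloroformate and N-methylmorpholine would give the mixed carbonic anhydride F13, which NaBH4 at −15 °C would reduce in the same flask to 16.

Step 3.
- What may go wrong: zerovalent palladium may ionise the C1 allylic acetate in competition. Attack may occur at the internal allyl terminus. The trisubstituted olefin geometry may be lost through syn–anti isomerisation of the allylpalladium intermediate.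
- Fallback, setting out from 3 and 4 and returning at 6: copper-mediated coupling of the terminal alkyne of 4 with 3 (CuI, NaI, K2CO3, DMF) would give the skipped enyne acetate F14 without an allylpalladium intermediate. Ruthenium-catalysed trans-hydrosilylation (Cp*Ru(MeCN)3PF6, (EtO)3SiH) would give the (Z)-alkenylsilane F15 (one regioisomer shown; either serves). Protodesilylation (CuI, Bu4NF) would give 6 with the 9E olefin.

## Further compounds

F1 | step 11 | (2E,6E)-3,7-dimethylundeca-2,6,10-trien-1-yl acetate | CC(=O)OC/C=C(C)/CC/C=C(C)/CCC=C
F2 | step 11 | (2E,6E)-3,7-dimethylundeca-2,6,10-trien-1-ol | OC/C=C(C)/CC/C=C(C)/CCC=C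
F3 | step 11 | [(2R,3R)-3-methyl-3-[(3E)-4-methylocta-3,7-dien-1-yl]oxiran-2-yl]methanol | OC[C@H]1O[C@]1(C)CC/C=C(C)/CCC=C
F4 | step 11 | (2S,3R)-3-methyl-3-[(3E)-4-methylocta-3,7-dien-1-yl]oxirane-2-carbaldehyde | O=C[C@H]1O[C@]1(C)CC/C=C(C)/CCC=C
F5 | step 11 | trans-lactone imide, analogue of 15 with a C11 vinyl terminus | O=C(N1[C@@H](Cc2ccccc2)COC1=O)[C@H]1CC(=O)O[C@@H]1[C@H]1O[C@]1(C)CC/C=C(C)/CCC=C
F6 | step 11 | hydroxymethyl lactone, analogue of 16 with a C11 vinyl terminus | OC[C@H]1CC(=O)O[C@@H]1[C@H]1O[C@]1(C)CC/C=C(C)/CCC=C
F7 | step 11 | lactone aldehyde, analogue of 17 with a C11 vinyl terminus | O=C[C@H]1CC(=O)O[C@@H]1[C@H]1O[C@]1(C)CC/C=C(C)/CCC=C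
F8 | step 11 | (14S)-C14 methallyl carbinol of F7 | C=C(C)C[C@H](O)[C@H]1CC(=O)O[C@@H]1[C@H]1O[C@]1(C)CC/C=C(C)/CCC=C
F9 | step 11 | triethylsilyl ether of F8 | C=C(C)C[C@H](O[Si](CC)(CC)CC)[C@H]1CC(=O)O[C@@H]1[C@H]1O[C@]1(C)CC/C=C(C)/CCC=C
F10 | step 8 | (2E,6E,9E)-3,7,11-trimethyldodeca-2,6,9,11-tetraenal | O=C/C=C(C)/CC/C=C(C)/C/C=C/C(C)=C
F11 | step 8 | methyl (3S,4R,5E,9E,12E)-3-{[(4S)-4-benzyl-2-oxo-1,3-oxazolidin-3-yl]carbonyl}-4-hydroxy-6,10,14-trimethylpentadeca-5,9,12,14-tetraenoate | O=C(N1[C@@H](Cc2ccccc2)COC1=O)[C@@H](CC(=O)OC)[C@H](O)/C=C(C)/CC/C=C(C)/C/C=C/C(C)=C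
F12 | step 9 | (2S,3S)-2-[(2R,3R)-3-[(3E,6E)-4,8-dimethylnona-3,6,8-trien-1-yl]-3-methyloxiran-2-yl]-5-oxooxolane-3-carboxylic acid | OC(=O)[C@H]1CC(=O)O[C@@H]1[C@H]1O[C@]1(C)CC/C=C(C)/C/C=C/C(C)=C
F13 | step 9 | isobutyl carbonic anhydride of F12 | CC(C)COC(=O)OC(=O)[C@H]1CC(=O)O[C@@H]1[C@H]1O[C@]1(C)CC/C=C(C)/C/C=C/C(C)=C
F14 | step 3 | (2E,6E)-3,7,11-trimethyldodeca-2,6,11-trien-9-yn-1-yl acetate | CC(=O)OC/C=C(C)/CC/C=C(C)/CC#CC(C)=C
F15 | step 3 | (2E,6E,9Z)-3,7,11-trimethyl-9-(triethoxysilyl)dodeca-2,6,9,11-tetraen-1-yl acetate | CC(=O)OC/C=C(C)/CC/C=C(C)/C/C(=C/C(C)=C)[Si](OCC)(OCC)OCC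
A1 | alternative 1 | 16-membered allyl β-keto lactone (C4 ketone, C5–C(=O)–O–C6 ester, C3 p-methoxybenzyl ether, C14 tert-butyldimethylsilyl ether) | COc1ccc(CO[C@@H]2C(=O)CC(=O)OC/C=C(C)/CC/C=C(C)/C[C@H](O[Si](C)(C)C(C)(C)C)[C@H]3CC(=O)O[C@H]23)cc1
A2 | alternative 1 | 14-membered C4 ketone | COc1ccc(CO[C@@H]2C(=O)CC/C=C(C)/CC/C=C(C)/C[C@H](O[Si](C)(C)C(C)(C)C)[C@H]3CC(=O)O[C@H]23)cc1
A3 | alternative 2 | open-chain diyne with methyl-capped C11 and C12 alkynes, free C14 hydroxyl and α-methylene lactone | C=C1C(=O)O[C@@H]([C@H]1[C@@H](O)CC#CC)[C@H]1O[C@]1(C)CC/C=C(C)/CCC#CC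
A4 | alternative 2 | 14-membered C11–C12 cycloalkyne | C=C1C(=O)O[C@H]2[C@H]1[C@@H](O)CC#CCC/C(C)=C/CC[C@@]1(C)O[C@H]21
A5 | alternative 3 | saturated epoxy lactone with terminal C13–C14 epoxide and methyl-capped C11–C12 alkyne | C1C(=O)O[C@@H]([C@H]1[C@@H]1CO1)[C@H]1O[C@]1(C)CC/C=C(C)/CCC#CC
A6 | alternative 3 | macrocyclic C14 alcohol of the saturated lactone | C1C(=O)O[C@H]2[C@H]1[C@@H](O)C/C(C)=C/CC/C(C)=C/CC[C@@]1(C)O[C@H]21
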